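The examiner puts the flasks and runs on the table and asks for the two final amounts of target.

| flask | substrate | reagent | temperature | remark | time |
|---|---|---|---|---|---|
| Monday's | 0.037 M (fed, over 3.0 min) | 0.50 equiv | 10 °C | run made earlier |  |
| Tuesday's | 0.041 M (fed, over 3.0 min) | 0.50 equiv | 25 °C | run made earlier |  |
| Sunday's | 0.042 M (fed, over 3.0 min) | 0.50 equiv | 10 °C | run made earlier |  |
| summer | 0.030 M | 0.500 equiv | 25 °C | everything together at the start | 2.0 min |
| midnight | 0.050 M (fed, over 3.0 min) | 0.500 equiv | 25 °C |  | 3.0 min |

- Monday's (time / min: target / %, substrate / %): 0.417: 0, 14.2; 1.00: 0.7, 32.9; 2.00: 2.2, 65.8; 3.00: 2.8, 97.1; 4.00: 4.8, 93.9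
- Tuesday's (time / s: target / %, substrate / %): 12.0: 0.3, 6.6; 30.0: 0, 16.4; 60.0: 1.8, 32.0; 90.0: 2.7, 47.6; 120: 4.9, 61.1
- Sunday's (time / min: target / %, substrate / %): 0.333: 0.3, 10.3; 0.667: 0.2, 22.5; 1.33: 0.4, 44.2; 2.00: 1.8, 65.3; 4.00: 9.4, 91.9

(standard deviation of a reading: 0.5 percentage points)

- the earlier runs were read with a standard deviation of 0.5 percentage points
- steps under discussion: substrate + reagent + by-product -> target + 2 by-product; substrate + reagent -> target + by-product
- where the amount of substrate changes, what is given in equivalents or mol% on it follows
- percentages count the whole charge, also what has not yet gone in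

* the flask that ends with the higher amount of target, in percent of the substrate charged, or "neither" when 2 percentage points or less lies between them (summer / midnight / neither)
* final target, as a percentage of the substrate charged, in summer
* final target, as a percentage of the substrate charged, in midnight

"What stands over both flasks?" Each step spends one reagent per target, so at 0.500 equiv the reagent is the limiting reagent, and the target stops at 50 % of the substrate charged.

"Which rate matters?" With both steps running, d[target]/dt = [substrate][reagent](a + b[by-product]), where a and b are the two rate constants. The by-product starts absent and grows by one per target, so [by-product] = [target]. Separating the variables gives ln(1 + b[target]/a) = bE, where E is the time integral of [substrate][reagent], reckoned as if nothing had been consumed.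

"Work out E." In summer the product stands still, so E = 9.00 × 10⁻⁴ M^2 min. In midnight [substrate] climbs in a straight line during the feed, so the integral is a triangle and E = 0.00188 M^2 min, the exposure. Midnight therefore gets twice the exposure of summer.

"What do the runs give?" I call [target]/E the return. Tuesday's run, at the same 25 °C, has E = 5.60 × 10⁻⁴ M^2 min at 120 s, and its 4.9 % of target reads as a return of 3.59 M⁻¹ min⁻¹. At that return summer reaches 10.8 % and midnight 13.4 %, two figures to be held against the margin of 2 percentage points.

"Why should the return grow?" The closed form gives [target] as an exponential of E, so the return rises with E. At 4.00 min, Sunday's run reads 9.4 % of target on a charge of 0.042 M and Monday's reads 4.8 % on 0.037 M, one pair of readings, each with a standard deviation of 0.5 points.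

"But doesn't E overcount?" It does: a target of 13.4 % means 26.8 % of midnight's reagent used. I cannot size that loss against the growth, but I commit to midnight ending higher.

The forecast said 11.5 % for summer and 21 % for midnight, so midnight, from “a second-order background plus an autocatalytic step”.

The simulation gives 13.2 % in summer and 24.4 % in midnight, so midnight ends higher.

    substrate + reagent + by-product → target + 2 by-product (k = 25.9 M⁻² s⁻¹, Ea = 35.0 kJ mol⁻¹)
    substrate + reagent → target + by-product (k = 0.0465 M⁻¹ s⁻¹, Ea = 59.0 kJ mol⁻¹)
    (constants at 25 °C)

Summer's return comes to 4.41 M⁻¹ min⁻¹ and midnight's to 6.50 M⁻¹ min⁻¹, which is higher at its larger exposure. A neighbour of midnight takes 0.850 equiv of reagent and keeps the same feed, so its triangle grows with the reagent to E = 0.00319 M^2 min. That neighbour holds 52.0 % of target at 3.00 min, a return of 8.16 M⁻¹ min⁻¹, above midnight's, with 39 % of its reagent still there.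

The readings stem from a simulated flask on assumed constants, noise included.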